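## Retrosynthetic overview

1. Target 17 is cut back at the two ring halogens (late directed bromochlorination of a 4-methylcyclohex-3-en-1-ol), at the ring methyl (enol triflate of a 4-hydroxycyclohexanone) and at the cyclopentyl C–Br (vinyl bromide from a cyclopentanone).
2. The cyclopentane is made first, by a (3+2) union of a 1,1-dimethyl-2-siloxyallyl cation (C3 unit CMe2–C(O)–CH2) with the isopropenyl group of 4-isopropenylanisole (C2 unit). This forms the CH2–CH2 bond and the CMe2–C(Me) bond between the two fully substituted carbons in one operation.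
3. Enabling feature: C1 of the cyclohexanol ring is carried as the ipso carbon of a p-methoxyphenyl ring. The alkene carbon that becomes the quaternary cyclopentane carbon is therefore benzylic and holds the cation. The arene is later turned into the cyclohexanol ring (phenol, para-quinol, 4-hydroxycyclohexanone), with oxygen entering on that same carbon.
4. Stereochemistry: the quaternary centre is set by the catalyst in the key step and relays to the cyclopentyl C–Br; the carbinol centre is set by a chiral lithium amide and relays to both halogen-bearing ring carbons in the last step.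
5. Ring order: cyclopentane (step 2), then the six-membered carbocycle is unmasked from the arene (steps 5–7).

Key step: step 2

Assumption: lithium (R,R)-bis(1-phenylethyl)amide is taken to remove in 12 the same enantiotopic α-proton as in 4-tert-butylcyclohexanone (where it leads to the (S)-enol derivative); if the sense proves opposite, the (S,S)-amide is used.

Remark: the descriptor of the cyclopentyl C1 changes from S (6–9) to R (10–17) only because the aryl carbon becomes an oxygen-bearing carbon of higher CIP priority; the spatial arrangement is unchanged.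

## Route

Step 1
Reactants: 1 3-bromo-3-methylbutan-2-one
Product: 2 [(3-bromo-3-methylbut-1-en-2-yl)oxy]triethylsilane
Conditions: Et3SiOTf, Et3N, CH2Cl2, 0 °C
Reagents that add atoms: triethylsilyl trifluoromethanesulfonate, CC[Si](CC)(CC)OS(=O)(=O)C(F)(F)F
Why: Soft enolisation with a silyl triflate and an amine base gives the only possible silyl enol ether (the other α-carbon is quaternary), the standard entry to 2-siloxyallyl halides.

Step 2
Reactants: 2 [(3-bromo-3-methylbut-1-en-2-yl)oxy]triethylsilane; 3 1-methoxy-4-(prop-1-en-2-yl)benzene (4-isopropenylanisole)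
Product: 6 (3S)-3-(4-methoxyphenyl)-2,2,3-trimethylcyclopentan-1-one, via siloxyallyl cation 4 (not isolated), via benzylic cation 5 (not isolated)
Conditions: chiral squaramide hydrogen-bond donor (tert-leucine 2-arylpyrrolidine amide type, 10 mol %), 2,6-di-tert-butyl-4-methylpyridine (0.2 equiv), 4 Å MS, toluene, −78 → −40 °C; aq. NaHCO3
Reagents that add atoms: none
Why: Proposed new method: The squaramide binds and abstracts bromide from the tertiary allylic bromide 2 to give the 2-siloxyallyl cation 4 as a chiral contact ion pair; the CH2 of styrene 3 attacks the CH2 terminus of 4 (first bond, CH2–CH2), giving the p-anisyl-stabilised tertiary benzylic cation 5 with a tetrasubstituted enol silane. The enol silane carbon then closes on the cation (second bond, CMe2–C(Me)Ar) in a cationic 5-(enolendo) Prins-type ring closure, and silyl transfer to bromide releases ketone 6 and the catalyst. The closest known reactions are the racemic (3+2) cyclocoupling of oxyallyl cations from α,α'-dibromoketones and Fe2(CO)9 with α-methylstyrenes (same 3-aryl-2,2,3-trimethylcyclopentanone skeleton), the ZnCl2-promoted cycloadditions of this class of siloxyallyl bromide, and enantioselective (4+3) cycloadditions of siloxyallyl cations under chiral hydrogen-bond-donor catalysis. The one new stereocentre, C3, is set in the ring closure, where the catalyst-bound bromide shields one face of the planar benzylic cation (catalyst control; the catalyst antipode that gives (S)-6 is used). The step needs the CH2 allyl terminus to bond first, closure through carbon and not oxygen, and closure faster than proton loss: the gem-dimethyl terminus is hindered, the anisyl ring places the charge on the carbon that must become quaternary, and the O-silyl group blocks closure through oxygen.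

Step 3
Reactants: 6 (3S)-3-(4-methoxyphenyl)-2,2,3-trimethylcyclopentan-1-one
Product: 7 1-[(1S)-3-bromo-1,2,2-trimethylcyclopent-3-en-1-yl]-4-methoxybenzene
Conditions: P(OPh)3, Br2, CH2Cl2, −60 °C; then 6, Et3N, −60 °C → reflux
Reagents that add atoms: bromine, BrBr
Why: Conversion of an enolisable ketone into a vinyl bromide with triphenyl phosphite dibromide; only C5 carries α-hydrogens (C2 is quaternary), so one regioisomer should form and the quaternary stereocentre is untouched.

Step 4
Reactants: 7 1-[(1S)-3-bromo-1,2,2-trimethylcyclopent-3-en-1-yl]-4-methoxybenzene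
Product: 8 1-[(1S,3S)-3-bromo-1,2,2-trimethylcyclopentyl]-4-methoxybenzene
Conditions: Mn(dpm)3 (10 mol %), PhSiH3, t-BuOOH, i-PrOH, 22 °C
Reagents that add atoms: none
Why: Mukaiyama-type hydrogen-atom-transfer hydrogenation adds H• to C4 and then delivers the second hydrogen to the α-bromo radical at C3 from the face anti to the aryl group, which should set the C–Br centre with Br cis to the aryl ring (also the more stable cis-1,3 arrangement) without the hydrogenolysis expected over palladium.

Step 5
Reactants: 8 1-[(1S,3S)-3-bromo-1,2,2-trimethylcyclopentyl]-4-methoxybenzene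
Product: 9 4-[(1S,3S)-3-bromo-1,2,2-trimethylcyclopentyl]phenol
Conditions: BBr3, CH2Cl2, −78 → 0 °C; H2O
Reagents that add atoms: none
Why: Lewis-acid demethylation of an aryl methyl ether with BBr3 at low temperature, which should leave the hindered secondary bromide alone.

Step 6
Reactants: 9 4-[(1S,3S)-3-bromo-1,2,2-trimethylcyclopentyl]phenol
Product: 11 4-[(1R,3S)-3-bromo-1,2,2-trimethylcyclopentyl]-4-hydroxycyclohexa-2,5-dien-1-one, via para-peroxyquinol 10 (not isolated)
Conditions: Oxone (2KHSO5·KHSO4·K2SO4), NaHCO3, MeCN–H2O, 20 °C; then Me2S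
Reagents that add atoms: Oxone (potassium peroxymonosulfate, the oxygen source), [K+].[O-]S(=O)(=O)OO
Why: Dearomatisation of a para-alkylphenol by singlet oxygen generated from Oxone gives the para-peroxyquinol, reduced in the same flask to the para-quinol; oxygen enters on the former ipso carbon, which is not yet a stereocentre because the two ring halves are identical.

Step 7
Reactants: 11 4-[(1R,3S)-3-bromo-1,2,2-trimethylcyclopentyl]-4-hydroxycyclohexa-2,5-dien-1-one
Product: 12 4-[(1R,3S)-3-bromo-1,2,2-trimethylcyclopentyl]-4-hydroxycyclohexan-1-one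
Conditions: H2 (1 atm), 5% Rh/Al2O3, EtOAc, 20 °C
Reagents that add atoms: none
Why: Heterogeneous hydrogenation of both enone C=C bonds over rhodium, chosen over palladium to avoid hydrogenolysis of the C–Br bond and of the doubly allylic tertiary C–O bond.

Step 8
Reactants: 12 4-[(1R,3S)-3-bromo-1,2,2-trimethylcyclopentyl]-4-hydroxycyclohexan-1-one
Product: 14 (4R)-4-[(1R,3S)-3-bromo-1,2,2-trimethylcyclopentyl]-4-hydroxycyclohex-1-en-1-yl trifluoromethanesulfonate, via dilithium alkoxide enolate 13 (not isolated)
Conditions: (R,R)-bis(1-phenylethyl)amine·HCl (2.3 equiv), n-BuLi (4.6 equiv), THF, −78 → 0 → −100 °C; 12; then PhNTf2, −78 → 0 °C; aq. NH4Cl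
Reagents that add atoms: N-phenylbis(trifluoromethanesulfonimide), O=S(=O)(N(c1ccccc1)S(=O)(=O)C(F)(F)F)C(F)(F)F
Why: Enantiotopic deprotonation of a 4,4-disubstituted cyclohexanone with a chiral lithium amide (LiCl present) and O-triflation of the enolate: after the first equivalent forms the alkoxide, the base removes one of the two enantiotopic axial α-protons under reagent control (the existing centres are remote), which fixes the arm that carries the double bond and makes C4 an (R) stereocentre.

Step 9
Reactants: 14 (4R)-4-[(1R,3S)-3-bromo-1,2,2-trimethylcyclopentyl]-4-hydroxycyclohex-1-en-1-yl trifluoromethanesulfonate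
Product: 15 (1R)-1-[(1R,3S)-3-bromo-1,2,2-trimethylcyclopentyl]-4-methylcyclohex-3-en-1-ol
Conditions: MeB(OH)2, Pd(dppf)Cl2 (5 mol %), K2CO3, 1,4-dioxane–H2O, 80 °C
Reagents that add atoms: methylboronic acid, CB(O)O
Why: Suzuki–Miyaura coupling of an enol triflate with methylboronic acid, which should leave the hindered secondary alkyl bromide and the tertiary alcohol untouched.

Step 10
Reactants: 15 (1R)-1-[(1R,3S)-3-bromo-1,2,2-trimethylcyclopentyl]-4-methylcyclohex-3-en-1-ol
Product: 17 (1R,3S,4S)-3-bromo-1-[(1R,3S)-3-bromo-1,2,2-trimethylcyclopentyl]-4-chloro-4-methylcyclohexan-1-ol, via titanium alkoxide 16 (not isolated)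
Conditions: ClTi(Oi-Pr)3 (1.5 equiv), NBS (1.2 equiv), hexanes–CH2Cl2, −20 → 0 °C
Reagents that add atoms: N-bromosuccinimide, O=C1CCC(=O)N1Br; chlorotitanium triisopropoxide, CC(C)O[Ti](Cl)(OC(C)C)OC(C)C
Why: Proposed new method: the tertiary alcohol is titanated in situ (16) and sits axial on the ring face opposite to the cyclopentyl group, so NBS should brominate the alkene on the cyclopentyl face while the titanium-bound chloride is handed over on the oxygen face (Br trans and Cl cis to OH, both halogen centres set in one event); chloride attack at the tertiary carbon gives 17 directly, and the trans-diaxial regioisomer from attack at the secondary carbon has antiperiplanar halogens and should re-form the same bromonium ion under the Lewis-acidic conditions until the diequatorial 17, which cannot, is left; the closest known reactions are the ClTi(Oi-Pr)3/NBS bromochlorination of allylic alcohols with chloride delivery from the titanium alkoxide and the diaxial-to-diequatorial interchange of vicinal dihalides.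

## Compound list

1 | 3-bromo-3-methylbutan-2-one | CC(=O)C(C)(C)Br | starting material
2 | [(3-bromo-3-methylbut-1-en-2-yl)oxy]triethylsilane | C=C(O[Si](CC)(CC)CC)C(C)(C)Br | intermediate
3 | 1-methoxy-4-(prop-1-en-2-yl)benzene (4-isopropenylanisole) | C=C(C)c1ccc(OC)cc1 | starting material
4 | 2-methyl-3-(triethylsilyloxy)but-3-en-2-ylium (siloxyallyl cation, bromide held by the catalyst) | C=C(O[Si](CC)(CC)CC)[C+](C)C.[Br-] | intermediate
5 | 2-(4-methoxyphenyl)-6-methyl-5-(triethylsilyloxy)hept-5-en-2-ylium (benzylic cation, bromide counter-ion) | CC(C)=C(O[Si](CC)(CC)CC)CC[C+](C)c1ccc(OC)cc1.[Br-] | intermediate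
6 | (3S)-3-(4-methoxyphenyl)-2,2,3-trimethylcyclopentan-1-one | CC1(C)C(=O)CC[C@@]1(C)c1ccc(OC)cc1 | intermediate
7 | 1-[(1S)-3-bromo-1,2,2-trimethylcyclopent-3-en-1-yl]-4-methoxybenzene | CC1(C)C(Br)=CC[C@@]1(C)c1ccc(OC)cc1 | intermediate
8 | 1-[(1S,3S)-3-bromo-1,2,2-trimethylcyclopentyl]-4-methoxybenzene (Br cis to aryl) | CC1(C)[C@@H](Br)CC[C@@]1(C)c1ccc(OC)cc1 | intermediate
9 | 4-[(1S,3S)-3-bromo-1,2,2-trimethylcyclopentyl]phenol | CC1(C)[C@@H](Br)CC[C@@]1(C)c1ccc(O)cc1 | intermediate
10 | 4-[(1R,3S)-3-bromo-1,2,2-trimethylcyclopentyl]-4-hydroperoxycyclohexa-2,5-dien-1-one | CC1(C)[C@@H](Br)CC[C@@]1(C)C1(OO)C=CC(=O)C=C1 | intermediate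
11 | 4-[(1R,3S)-3-bromo-1,2,2-trimethylcyclopentyl]-4-hydroxycyclohexa-2,5-dien-1-one | CC1(C)[C@@H](Br)CC[C@@]1(C)C1(O)C=CC(=O)C=C1 | intermediate
12 | 4-[(1R,3S)-3-bromo-1,2,2-trimethylcyclopentyl]-4-hydroxycyclohexan-1-one | CC1(C)[C@@H](Br)CC[C@@]1(C)C1(O)CCC(=O)CC1 | intermediate
13 | dilithium (4R)-4-[(1R,3S)-3-bromo-1,2,2-trimethylcyclopentyl]-4-oxidocyclohex-1-en-1-olate | CC1(C)[C@@H](Br)CC[C@@]1(C)[C@@]1([O-])CCC([O-])=CC1.[Li+].[Li+] | intermediate
14 | (4R)-4-[(1R,3S)-3-bromo-1,2,2-trimethylcyclopentyl]-4-hydroxycyclohex-1-en-1-yl trifluoromethanesulfonate | CC1(C)[C@@H](Br)CC[C@@]1(C)[C@@]1(O)CCC(OS(=O)(=O)C(F)(F)F)=CC1 | intermediate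
15 | (1R)-1-[(1R,3S)-3-bromo-1,2,2-trimethylcyclopentyl]-4-methylcyclohex-3-en-1-ol | CC1(C)[C@@H](Br)CC[C@@]1(C)[C@@]1(O)CCC(C)=CC1 | intermediate
16 | chlorodi(propan-2-yloxy)titanium alkoxide of 15 | CC1(C)[C@@H](Br)CC[C@@]1(C)[C@@]1(O[Ti](Cl)(OC(C)C)OC(C)C)CCC(C)=CC1 | intermediate
17 | (1R,3S,4S)-3-bromo-1-[(1R,3S)-3-bromo-1,2,2-trimethylcyclopentyl]-4-chloro-4-methylcyclohexan-1-ol | CC1(C)[C@@H](Br)CC[C@@]1(C)[C@@]1(O)CC[C@](C)(Cl)[C@@H](Br)C1 | target

## Step count and risks

Total step count: 10. Longest linear sequence: 10 steps (from 1; compound 3 enters at step 2).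

Steps most likely to fail:

Step 2 (proposed method). The ring closure may proceed with insufficient enantiofacial control, or proton loss from the benzylic cation and arylation of the anisole ring may outrun closure. The fallback uses the known racemic iron-mediated cyclocoupling followed by resolution; it sets out from 1 and 3 and returns at 6. Bromination of 1 at its methyl group (Br2, AcOH) gives 1,3-dibromo-3-methylbutan-2-one F1. F1 and 3 with Fe2(CO)9 in benzene at 55 °C (reductive generation of the iron-bound oxyallyl cation, the known route from α-methylstyrenes to 3-aryl-2,2,3-trimethylcyclopentanones) give racemic 3-(4-methoxyphenyl)-2,2,3-trimethylcyclopentan-1-one F2. Preparative chromatography of F2 on a chiral stationary phase delivers (S)-ketone 6.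

Step 10 (proposed method). Chloride may be captured at the secondary carbon without later equilibration, the hydroxyl may close onto the bromonium ion, or the tertiary carbinol may ionise. The fallback is stepwise and sets out from 15 and returns at 17. NBS alone in CH2Cl2 at 0 °C (bromoetherification, a known reaction of 4-methylcyclohex-3-en-1-ols) gives the bridged bromo ether (1S,2S,4R)-2-bromo-4-[(1R,3S)-3-bromo-1,2,2-trimethylcyclopentyl]-1-methyl-7-oxabicyclo[2.2.1]heptane F3, with oxygen bridging C1 and C4 and bromine anti to the bridge. Dry HCl in CH2Cl2 at −20 °C (acid cleavage of a tertiary cineole-type ether by a hydrogen halide) should open the C–O bond at the methyl-bearing carbon, whose ionisation is assisted by the antiperiplanar bromine, and return chloride on the oxygen face to give 17.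

Step 4. Hydrogen may be delivered to the wrong face of the bromine-bearing radical, or bromine may be lost reductively. The fallback sets the same centre by tin hydride reduction of a geminal dibromide; it sets out from 6 and returns at 8. Hydrazine hydrate in refluxing ethanol converts 6 into the hydrazone of (3S)-3-(4-methoxyphenyl)-2,2,3-trimethylcyclopentan-1-one F4. CuBr2 and Et3N in methanol turn F4 into 1-[(1S)-3,3-dibromo-1,2,2-trimethylcyclopentyl]-4-methoxybenzene F5. One equivalent of Bu3SnH with AIBN in benzene at 80 °C removes one bromine; the α-bromo radical should take hydrogen on the face anti to the aryl group and give 8.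

Further compounds
F1 | step 2 | 1,3-dibromo-3-methylbutan-2-one | CC(C)(Br)C(=O)CBr
F2 | step 2 | racemic 3-(4-methoxyphenyl)-2,2,3-trimethylcyclopentan-1-one | CC1(C)C(=O)CCC1(C)c1ccc(OC)cc1
F3 | step 10 | (1S,2S,4R)-2-bromo-4-[(1R,3S)-3-bromo-1,2,2-trimethylcyclopentyl]-1-methyl-7-oxabicyclo[2.2.1]heptane | CC1(C)[C@@H](Br)CC[C@@]1(C)[C@@]1(O2)CC[C@@]2(C)[C@@H](Br)C1
F4 | step 4 | hydrazone of (3S)-3-(4-methoxyphenyl)-2,2,3-trimethylcyclopentan-1-one | CC1(C)C(=NN)CC[C@@]1(C)c1ccc(OC)cc1
F5 | step 4 | 1-[(1S)-3,3-dibromo-1,2,2-trimethylcyclopentyl]-4-methoxybenzene | CC1(C)C(Br)(Br)CC[C@@]1(C)c1ccc(OC)cc1
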